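Numbering is that of eremophilane: ring A = C1–C5/C10, ring B = C5–C10, side chain C11–C13. Ring B is a cyclohexene whose C6=C7 bond lies opposite C9–C10 and whose C8 carries oxygen. This is the retron of a [4+2] addition of a 1-oxygenated diene C5=C6–C7=C8 to C9=C10, and C1–C4 of ring A is the four-carbon tether from C5 to C10.
Retrosynthesis: first re-add a tert-butyl ester at C9 (helper, lost later as CO2) and take C8 and C12 down to silyl ethers. Then cut C8–C9 and C5–C10 together, which opens both rings to an acyclic triene. Then cut C6–C7 (sp2–sp2 coupling), and finally C3–C4, C5–CH3, C9=C10 and C7–C8.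
Forward: the chain C9–C6 is built linearly as the Z-vinyl iodide 13. C7 (from CH2Br2), C8 and C11–C13 come as the silyl ynol ether 18. The two are joined at C6–C7, one thermal step closes rings A and B, and five functional-group steps finish.
Stereochemistry: C4 comes from (S)-but-3-yn-2-ol by chirality transfer, C3 from the anti-selective allenylzinc addition, and C11 from methyl (S)-3-hydroxy-2-methylpropanoate. C5 and C10 are set in the cycloaddition, where the Z geometry of C5=C6 forces the cis ring fusion and allylic strain at C4 picks the face. C8 and C9 are transient.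

Key step: step 9

Remark: in 23–26, F6 and F11, C9 is the enolisable carbon of a β-keto ester and is written without a descriptor; it ends as CH2.

Step 1
Reactants: 1 (S)-but-3-yn-2-ol
Product: 2 (S)-but-3-yn-2-yl methanesulfonate
Conditions: MsCl, Et3N, CH2Cl2, −78 → 0 °C
Reagents that add atoms: methanesulfonyl chloride, CS(=O)(=O)Cl
Why: O-sulfonylation leaves the C–O bond and the stereocentre untouched and installs the leaving group for the propargylation.

Step 2
Reactants: 2 (S)-but-3-yn-2-yl methanesulfonate; 3 (Z)-hept-4-enal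
Product: 5 (3R,4S,7Z)-3-methyldec-7-en-1-yn-4-ol, via allenylzinc reagent 4 (not isolated)
Conditions: Pd(OAc)2 (5 mol %), PPh3 (5 mol %), Et2Zn (3 equiv), THF, −78 → −20 °C; aq. HCl
Reagents that add atoms: diethylzinc, CC[Zn]CC (its atoms stay only in 4)
Why: Marshall propargylation, in which zerovalent palladium should open 2 in an anti SN2′ sense, Et2Zn transmetalates to the configurationally stable allenylzinc 4, and its cyclic SE2′ addition to 3 sets C4 by chirality transfer (net inversion) and C3 through the anti-selective chair-like transition state.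

Step 3
Reactants: 5 (3R,4S,7Z)-3-methyldec-7-en-1-yn-4-ol
Product: 8 (1Z,3R,4S,7Z)-1-iodo-2,3-dimethyldeca-1,7-dien-4-ol, via syn-methylalumination adduct 6 (not isolated), via chelated Z-alkenylalane 7 (not isolated)
Conditions: Me3Al (3 equiv), Cp2ZrCl2 (0.25 equiv), ClCH2CH2Cl, rt; then reflux; then I2, THF, −30 → 0 °C; aq. K2CO3
Reagents that add atoms: trimethylaluminium, C[Al](C)C; iodine, II
Why: Negishi carboalumination adds CH3 to C5 and Al to C6 in a syn sense, heating lets the alkenylalane invert to the Z isomer held as the six-membered aluminium alkoxide chelate 7 (the known anti-carbometalation of homopropargylic alcohols), and iodinolysis with retention should give the Z iodide, while the 1,2-disubstituted alkene is inert to this reagent.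

Step 4
Reactants: 8 (1Z,3R,4S,7Z)-1-iodo-2,3-dimethyldeca-1,7-dien-4-ol; 9 angelic acid
Product: 11 (1Z,3R,4S,7Z)-1-iodo-2,3-dimethyldeca-1,7-dien-4-yl (Z)-2-methylbut-2-enoate, via mixed anhydride 10 (not isolated)
Conditions: 9, 2,4,6-Cl3C6H2COCl, Et3N, toluene, rt; then 8, 80 °C
Reagents that add atoms: 2,4,6-trichlorobenzoyl chloride, O=C(Cl)c1c(Cl)cc(Cl)cc1Cl (its atoms stay only in 10)
Why: Yamaguchi-type acylation through 10 without a nucleophilic catalyst is a known stereoconservative angeloylation, so the Z geometry of the angelate should hold, and C3 is acylated on oxygen only.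

Step 5
Reactants: 11 (1Z,3R,4S,7Z)-1-iodo-2,3-dimethyldeca-1,7-dien-4-yl (Z)-2-methylbut-2-enoate; 12 tert-butyl acrylate
Product: 13 tert-butyl (2E,6S,7R,8Z)-9-iodo-7,8-dimethyl-6-[(Z)-2-methylbut-2-enoyloxy]nona-2,8-dienoate
Conditions: 12 (5 equiv), second-generation Grubbs catalyst (5 mol %), CH2Cl2, 40 °C
Reagents that add atoms: none
Why: Cross metathesis of a 1,2-disubstituted alkene with an acrylate is reliably E-selective, and the trisubstituted vinyl iodide and angelate alkenes are too hindered or too electron-poor to enter the catalytic cycle.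

Step 6
Reactants: 14 methyl (S)-3-hydroxy-2-methylpropanoate
Product: 15 methyl (S)-3-(tert-butyldimethylsilyloxy)-2-methylpropanoate
Conditions: TBSCl, imidazole, CH2Cl2, rt
Reagents that add atoms: tert-butyldimethylsilyl chloride, CC(C)(C)[Si](C)(C)Cl
Why: Standard silylation of the primary alcohol under weakly basic conditions leaves the α-stereocentre (future C11) intact.

Step 7
Reactants: 15 methyl (S)-3-(tert-butyldimethylsilyloxy)-2-methylpropanoate
Product: 18 (R)-4-(tert-butyldimethylsilyloxy)-3-methyl-1-(triisopropylsilyloxy)but-1-yne, via dibromo enolate 16 (not isolated), via lithium ynolate 17 (not isolated)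
Conditions: CH2Br2, LiTMP, THF, −78 °C, then 15; LiHMDS, −78 → −20 °C; n-BuLi, −78 °C → rt; TIPSOTf, −78 → 0 °C
Reagents that add atoms: dibromomethane, BrCBr; triisopropylsilyl trifluoromethanesulfonate, CC(C)[Si](C(C)C)(C(C)C)OS(=O)(=O)C(F)(F)F; lithium hexamethyldisilazide, [Li]N([Si](C)(C)C)[Si](C)(C)C (lithium stays only in 16 and 17)
Why: Kowalski ynolate formation, in which LiCHBr2 adds to the ester, enolate 16 undergoes Br/Li exchange and a 1,2-shift of C11 (with retention) onto the carbenoid carbon to give ynolate 17, and the bulky silyl triflate silylates it on oxygen to the isolable silyl ynol ether.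

Step 8
Reactants: 18 (R)-4-(tert-butyldimethylsilyloxy)-3-methyl-1-(triisopropylsilyloxy)but-1-yne; 13 tert-butyl (2E,6S,7R,8Z)-9-iodo-7,8-dimethyl-6-[(Z)-2-methylbut-2-enoyloxy]nona-2,8-dienoate
Product: 20 tert-butyl (2E,6S,7R,8Z,10Z)-10-[(2R)-1-(tert-butyldimethylsilyloxy)propan-2-yl]-7,8-dimethyl-6-[(Z)-2-methylbut-2-enoyloxy]-11-(triisopropylsilyloxy)undeca-2,8,10-trienoate, via alkenylborane 19 (not isolated)
Conditions: 18, Cy2BH, THF, 0 °C → rt; then 13, Pd(PPh3)4 (5 mol %), aq. K3PO4, THF, 45 °C
Reagents that add atoms: dicyclohexylborane, B(C1CCCCC1)C1CCCCC1 (its atoms stay only in 19)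
Why: Proposed new method: hydroboration of a silyl ynol ether has no direct precedent; the oxygen lone pair polarises the triple bond, so electrophilic boron should bind the β-carbon C7 and hydride the oxygen-bearing C8 in a four-centre syn addition that places OTIPS trans to boron, and the Suzuki–Miyaura coupling then runs with retention at both sp2 carbons to leave OTIPS trans to C6 and C4 cis to C7; the closest known reaction type is the hydroboration of alkyl ynol ethers such as ethoxyethyne to (E)-2-alkoxyvinylboranes followed by palladium-catalysed cross-coupling.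

Step 9
Reactants: 20 tert-butyl (2E,6S,7R,8Z,10Z)-10-[(2R)-1-(tert-butyldimethylsilyloxy)propan-2-yl]-7,8-dimethyl-6-[(Z)-2-methylbut-2-enoyloxy]-11-(triisopropylsilyloxy)undeca-2,8,10-trienoate
Product: 21 tert-butyl (11R)-3β-angeloyloxy-12-(tert-butyldimethylsilyloxy)-8β-(triisopropylsilyloxy)-10βH-eremophil-6-ene-9β-carboxylate
Conditions: toluene (0.01 M), BHT (cat.), 130 °C, sealed base-washed tube
Reagents that add atoms: none
Why: Heating should trigger a concerted, asynchronous suprafacial [4π+2π] cycloaddition (type 1 intramolecular Diels–Alder reaction of a 1,7,9-decatriene, closest known type the cyclisation of Z-diene decatrienoates to cis-decalins and of 1-silyloxydienes onto enoates), in which the C8 oxygen makes C5 the nucleophilic diene terminus that bonds first to the enoate β-carbon C10 while C8–C9 follows. Ring B closes as the new cyclohexene C5–C6=C7–C8–C9–C10, and ring A closes in the fused mode through the same C5–C10 bond with the tether C1–C4 in a chair-like six-membered array. Because the tether sits in the inside (Z) position of C5, only the transition state with C1 exo is within reach, so C5–CH3 and H10 must come out cis (cis-decalin, C10 set relative to C5). The face, and with it C5, is set by C4: allylic 1,3-strain against C7 holds H4 in the diene plane, C3 carries the dienophile to one face and the C4 methyl group points to the other, which gives the 4β,5β-dimethyl relation, and the C11 rotamer with its hydrogen eclipsing C7=C8 turns only its methyl group towards the incoming enoate (matched). The E-enoate then lies with CO2t-Bu endo, so the C9 ester and the outside C8–OTIPS group should both be β, two centres that are erased later. The step needs chemoselectivity for the enoate over the angelate (trisubstituted, held away by its ester tether) and over the 1,5-hydrogen shift from C4 to C8 (which needs H4 perpendicular to the diene, the strained rotamer), while the regiochemistry is fixed by the tether and matched by the donor–acceptor polarity.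

Step 10
Reactants: 21 tert-butyl (11R)-3β-angeloyloxy-12-(tert-butyldimethylsilyloxy)-8β-(triisopropylsilyloxy)-10βH-eremophil-6-ene-9β-carboxylate
Product: 22 tert-butyl (11R)-3β-angeloyloxy-8β,12-dihydroxy-10βH-eremophil-6-ene-9β-carboxylate
Conditions: HF·pyridine, pyridine, THF, 0 °C → rt
Reagents that add atoms: none
Why: Fluoride cleavage of both silyl ethers in a buffered, weakly acidic medium avoids the β-elimination or retro-aldol that a basic fluoride source could start at the β-hydroxy ester, and no stereocentre is touched.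

Step 11
Reactants: 22 tert-butyl (11R)-3β-angeloyloxy-8β,12-dihydroxy-10βH-eremophil-6-ene-9β-carboxylate
Product: 23 tert-butyl (11R)-3β-angeloyloxy-8,12-dioxo-10βH-eremophil-6-ene-9-carboxylate
Conditions: (COCl)2, DMSO, CH2Cl2, −78 °C; i-Pr2NEt, −78 → −30 °C; cold pH 7 buffer
Reagents that add atoms: none
Why: In the Swern oxidation both hydroxyls become alkoxysulfonium salts at −78 °C before any carbonyl group exists, so the 1,4-diol cannot drain through a lactol to the 12,8-lactone, and the hindered base with a cold quench should spare the C11–H.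

Step 12
Reactants: 23 tert-butyl (11R)-3β-angeloyloxy-8,12-dioxo-10βH-eremophil-6-ene-9-carboxylate
Product: 24 (11R)-3β-angeloyloxy-9-(tert-butoxycarbonyl)-8-oxo-10βH-eremophil-6-en-12-oic acid
Conditions: NaClO2, NaH2PO4, 2-methylbut-2-ene (excess), t-BuOH/H2O, 0 °C
Reagents that add atoms: sodium chlorite, [Na+].[O-]Cl=O
Why: The Pinnick oxidation works at buffered, weakly acidic pH where α-stereocentres of aldehydes are normally kept, and the excess alkene traps HOCl before it can chlorinate the β-keto ester.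

Step 13
Reactants: 24 (11R)-3β-angeloyloxy-9-(tert-butoxycarbonyl)-8-oxo-10βH-eremophil-6-en-12-oic acid
Product: 25 methyl (11R)-3β-angeloyloxy-9-(tert-butoxycarbonyl)-8-oxo-10βH-eremophil-6-en-12-oate
Conditions: TMSCHN2, toluene/MeOH (4:1), 0 °C
Reagents that add atoms: (trimethylsilyl)diazomethane, C[Si](C)(C)C=[N+]=[N-]
Why: Base-free O-methylation of the carboxylic acid, by far the most acidic site, forms the methyl ester without any enolisation at C11.

Step 14
Reactants: 25 methyl (11R)-3β-angeloyloxy-9-(tert-butoxycarbonyl)-8-oxo-10βH-eremophil-6-en-12-oate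
Product: 27 methyl (11R)-3β-angeloyloxy-8-oxo-10βH-eremophil-6-en-12-oate (CNP0323033.1), via β-keto acid 26 (not isolated)
Conditions: TFA/CH2Cl2 (1:4), 0 °C → rt; evaporate; toluene, 80 °C
Reagents that add atoms: none
Why: Acidolysis of the tert-butyl ester (loss of isobutene) gives β-keto acid 26, which loses CO2 through the usual six-membered cyclic transition state, and the methyl ester, the angelate and C11 (not enolisable through the C8 ketone) should survive the acid.

Compound list
1 | (S)-but-3-yn-2-ol | C#C[C@H](C)O | starting material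
2 | (S)-but-3-yn-2-yl methanesulfonate | C#C[C@H](C)OS(C)(=O)=O | intermediate
3 | (Z)-hept-4-enal | CC/C=C\CCC=O | starting material
4 | (M)-buta-1,2-dienyl(ethyl)zinc | [H]C([Zn]CC)=[C@@]=C([H])C | intermediate
5 | (3R,4S,7Z)-3-methyldec-7-en-1-yn-4-ol | O[C@@H](CC/C=C\CC)[C@@H](C#C)C | intermediate
6 | (E)-alkenyl(dimethyl)alane dimethylaluminium alkoxide from syn methylalumination of 5 | C[Al](C)O[C@@H](CC/C=C\CC)[C@@H](/C(C)=C/[Al](C)C)C | intermediate
7 | six-membered 1,2-oxaluminine chelate (Z-alkenylalane, Al bound to C6 and to the C3 oxygen) | C[Al]1O[C@@H](CC/C=C\CC)[C@H](C)C(C)=C1 | intermediate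
8 | (1Z,3R,4S,7Z)-1-iodo-2,3-dimethyldeca-1,7-dien-4-ol | O[C@@H](CC/C=C\CC)[C@@H](/C(C)=C\I)C | intermediate
9 | angelic acid, (Z)-2-methylbut-2-enoic acid | C/C=C(/C)C(=O)O | starting material
10 | angelic 2,4,6-trichlorobenzoic anhydride | C/C=C(/C)C(=O)OC(=O)c1c(Cl)cc(Cl)cc1Cl | intermediate
11 | (1Z,3R,4S,7Z)-1-iodo-2,3-dimethyldeca-1,7-dien-4-yl (Z)-2-methylbut-2-enoate | C/C=C(/C)C(=O)O[C@@H](CC/C=C\CC)[C@@H](/C(C)=C\I)C | intermediate
12 | tert-butyl acrylate | C=CC(=O)OC(C)(C)C | starting material
13 | tert-butyl (2E,6S,7R,8Z)-9-iodo-7,8-dimethyl-6-[(Z)-2-methylbut-2-enoyloxy]nona-2,8-dienoate | C/C=C(/C)C(=O)O[C@@H](CC/C=C/C(=O)OC(C)(C)C)[C@@H](/C(C)=C\I)C | intermediate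
14 | methyl (S)-3-hydroxy-2-methylpropanoate | COC(=O)[C@@H](C)CO | starting material
15 | methyl (S)-3-(tert-butyldimethylsilyloxy)-2-methylpropanoate | COC(=O)[C@@H](C)CO[Si](C)(C)C(C)(C)C | intermediate
16 | lithium enolate of (S)-1,1-dibromo-4-(tert-butyldimethylsilyloxy)-3-methylbutan-2-one | [Li+].[O-]C(=C(Br)Br)[C@@H](C)CO[Si](C)(C)C(C)(C)C | intermediate
17 | lithium (R)-4-(tert-butyldimethylsilyloxy)-3-methylbut-1-yn-1-olate | [Li+].[O-]C#C[C@@H](C)CO[Si](C)(C)C(C)(C)C | intermediate
18 | (R)-4-(tert-butyldimethylsilyloxy)-3-methyl-1-(triisopropylsilyloxy)but-1-yne | CC(C)[Si](C(C)C)(C(C)C)OC#C[C@@H](C)CO[Si](C)(C)C(C)(C)C | intermediate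
19 | [(1Z,3R)-4-(tert-butyldimethylsilyloxy)-3-methyl-1-(triisopropylsilyloxy)but-1-en-2-yl]dicyclohexylborane (OTIPS trans to boron) | CC(C)[Si](C(C)C)(C(C)C)O/C=C(/B(C1CCCCC1)C1CCCCC1)[C@@H](C)CO[Si](C)(C)C(C)(C)C | intermediate
20 | tert-butyl (2E,6S,7R,8Z,10Z)-10-[(2R)-1-(tert-butyldimethylsilyloxy)propan-2-yl]-7,8-dimethyl-6-[(Z)-2-methylbut-2-enoyloxy]-11-(triisopropylsilyloxy)undeca-2,8,10-trienoate | C/C=C(/C)C(=O)O[C@@H](CC/C=C/C(=O)OC(C)(C)C)[C@@H](/C(C)=C\C(=C\O[Si](C(C)C)(C(C)C)C(C)C)[C@@H](C)CO[Si](C)(C)C(C)(C)C)C | intermediate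
21 | tert-butyl (11R)-3β-angeloyloxy-12-(tert-butyldimethylsilyloxy)-8β-(triisopropylsilyloxy)-10βH-eremophil-6-ene-9β-carboxylate | C/C=C(/C)C(=O)O[C@H]1CC[C@@H]2[C@@H](C(=O)OC(C)(C)C)[C@@H](O[Si](C(C)C)(C(C)C)C(C)C)C([C@@H](C)CO[Si](C)(C)C(C)(C)C)=C[C@]2(C)[C@H]1C | intermediate
22 | tert-butyl (11R)-3β-angeloyloxy-8β,12-dihydroxy-10βH-eremophil-6-ene-9β-carboxylate | C/C=C(/C)C(=O)O[C@H]1CC[C@@H]2[C@@H](C(=O)OC(C)(C)C)[C@@H](O)C([C@@H](C)CO)=C[C@]2(C)[C@H]1C | intermediate
23 | tert-butyl (11R)-3β-angeloyloxy-8,12-dioxo-10βH-eremophil-6-ene-9-carboxylate | C/C=C(/C)C(=O)O[C@H]1CC[C@@H]2C(C(=O)OC(C)(C)C)C(=O)C([C@@H](C)C=O)=C[C@]2(C)[C@H]1C | intermediate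
24 | (11R)-3β-angeloyloxy-9-(tert-butoxycarbonyl)-8-oxo-10βH-eremophil-6-en-12-oic acid | C/C=C(/C)C(=O)O[C@H]1CC[C@@H]2C(C(=O)OC(C)(C)C)C(=O)C([C@@H](C)C(=O)O)=C[C@]2(C)[C@H]1C | intermediate
25 | methyl (11R)-3β-angeloyloxy-9-(tert-butoxycarbonyl)-8-oxo-10βH-eremophil-6-en-12-oate | C/C=C(/C)C(=O)O[C@H]1CC[C@@H]2C(C(=O)OC(C)(C)C)C(=O)C([C@@H](C)C(=O)OC)=C[C@]2(C)[C@H]1C | intermediate
26 | (11R)-3β-angeloyloxy-12-methoxy-8,12-dioxo-10βH-eremophil-6-ene-9-carboxylic acid | C/C=C(/C)C(=O)O[C@H]1CC[C@@H]2C(C(=O)O)C(=O)C([C@@H](C)C(=O)OC)=C[C@]2(C)[C@H]1C | intermediate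
27 | methyl (11R)-3β-angeloyloxy-8-oxo-10βH-eremophil-6-en-12-oate, (3S,4R,5R,10R,11R), CNP0323033.1 | C/C=C(/C)C(=O)O[C@H]1CC[C@@H]2CC(=O)C([C@@H](C)C(=O)OC)=C[C@]2(C)[C@H]1C | target

Total step count: 14. Longest linear sequence: 12 steps (steps 1–5 and 8–14); steps 6 and 7 form the short branch.

Steps most likely to fail

Step 8 (labelled step).
- What may go wrong: the bulk at C11 may override the electronic bias and send boron to C8. The β-silyloxy alkenylborane may lose boron or the silyl group under the basic coupling. The coupling of two hindered sp2 partners may stall.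
- Fallback: the fallback uses known chemistry only. It leaves the C8 oxygen out of the diene and adds it after the cycloaddition; it sets out from 15 (with 13) and comes back at 24.
- Boronate from 15: compound 15 is reduced with i-Bu2AlH at −78 °C to (S)-3-(tert-butyldimethylsilyloxy)-2-methylpropanal F1. F1 is homologated with the Ohira–Bestmann reagent (K2CO3, MeOH) to (R)-4-(tert-butyldimethylsilyloxy)-3-methylbut-1-yne F2. α-Selective hydroalumination (Ni(dppp)Cl2 cat., i-Bu2AlH) with a MeOBpin quench converts F2 into the 1,1-disubstituted alkenyl boronate F3.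
- Return to 24: Suzuki–Miyaura coupling of F3 with 13 gives the C8-unsubstituted triene F4. Its thermal intramolecular Diels–Alder reaction, under the same Z-diene and C4 control but at higher temperature, gives the eremophil-6-ene ester F5. Allylic oxidation of the only ring allylic CH2 (C8) with CrO3/3,5-dimethylpyrazole gives the enone F6. CrO3/aq. H2SO4/acetone then turns the primary silyl ether of F6 directly into acid 24.

Step 9.
- What may go wrong: the doubly hindered s-cis diene (C4 inside) may add so slowly that the 1,5-hydrogen shift, loss of the enol silyl ether or attack on the angelate take over. The pseudo-axial C3 oxygen, syn to C5–CH3 in the chair-like tether, may also erode the facial selectivity.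
- Fallback: the fallback replaces the activating group by the far stronger aldehyde. This lowers the temperature needed and also opens a stepwise Me2AlCl-promoted vinylogous Mukaiyama–Michael/aldol closure of the same two bonds. It sets out from 11 and comes back at 21.
- Sequence: cross metathesis of 11 with crotonaldehyde (second-generation Grubbs catalyst) gives the enal iodide F7. Coupling with alkenylborane 19 as in step 8 gives the trienal F8. Cyclisation at 60–80 °C gives the 9β-carbaldehyde F9. Pinnick oxidation gives the 9β-carboxylic acid F10, and tert-butyl 2,2,2-trichloroacetimidate converts F10 into 21.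

Step 11.
- What may go wrong: the amine base may epimerise C11 or move the C6=C7 bond into conjugation in the α-alkenyl aldehyde. Incomplete double activation may let the hydroxy aldehyde close to a lactol.
- Fallback: the fallback separates the two oxidations, uses no base and never isolates the aldehyde. It sets out from 22 and comes back at 24.
- Sequence: MnO2 in CH2Cl2 oxidises only the allylic C8 alcohol to the hydroxy enone F11. Any hemiketal form of F11 is tertiary and cannot be over-oxidised. TEMPO/PhI(OAc)2 in aqueous MeCN then takes the primary alcohol straight to acid 24.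

Further compounds
F1 | step 8 | (S)-3-(tert-butyldimethylsilyloxy)-2-methylpropanal | O=C[C@@H](C)CO[Si](C)(C)C(C)(C)C
F2 | step 8 | (R)-4-(tert-butyldimethylsilyloxy)-3-methylbut-1-yne | C#C[C@@H](C)CO[Si](C)(C)C(C)(C)C
F3 | step 8 | 2-[(R)-4-(tert-butyldimethylsilyloxy)-3-methylbut-1-en-2-yl]-4,4,5,5-tetramethyl-1,3,2-dioxaborolane | C=C(B1OC(C)(C)C(C)(C)O1)[C@@H](C)CO[Si](C)(C)C(C)(C)C
F4 | step 8 | tert-butyl (2E,6S,7R,8Z)-10-[(2R)-1-(tert-butyldimethylsilyloxy)propan-2-yl]-7,8-dimethyl-6-[(Z)-2-methylbut-2-enoyloxy]undeca-2,8,10-trienoate | C/C=C(/C)C(=O)O[C@@H](CC/C=C/C(=O)OC(C)(C)C)[C@@H](/C(C)=C\C(=C)[C@@H](C)CO[Si](C)(C)C(C)(C)C)C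
F5 | step 8 | tert-butyl (11R)-3β-angeloyloxy-12-(tert-butyldimethylsilyloxy)-10βH-eremophil-6-ene-9β-carboxylate | C/C=C(/C)C(=O)O[C@H]1CC[C@@H]2[C@@H](C(=O)OC(C)(C)C)CC([C@@H](C)CO[Si](C)(C)C(C)(C)C)=C[C@]2(C)[C@H]1C
F6 | step 8 | tert-butyl (11R)-3β-angeloyloxy-12-(tert-butyldimethylsilyloxy)-8-oxo-10βH-eremophil-6-ene-9-carboxylate | C/C=C(/C)C(=O)O[C@H]1CC[C@@H]2C(C(=O)OC(C)(C)C)C(=O)C([C@@H](C)CO[Si](C)(C)C(C)(C)C)=C[C@]2(C)[C@H]1C
F7 | step 9 | (1Z,3R,4S,7E)-1-iodo-2,3-dimethyl-9-oxonona-1,7-dien-4-yl (Z)-2-methylbut-2-enoate | C/C=C(/C)C(=O)O[C@@H](CC/C=C/C=O)[C@@H](/C(C)=C\I)C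
F8 | step 9 | trienal analogue of 20 (CHO in place of CO2t-Bu) | C/C=C(/C)C(=O)O[C@@H](CC/C=C/C=O)[C@@H](/C(C)=C\C(=C\O[Si](C(C)C)(C(C)C)C(C)C)[C@@H](C)CO[Si](C)(C)C(C)(C)C)C
F9 | step 9 | (11R)-3β-angeloyloxy-12-(tert-butyldimethylsilyloxy)-8β-(triisopropylsilyloxy)-10βH-eremophil-6-ene-9β-carbaldehyde | C/C=C(/C)C(=O)O[C@H]1CC[C@@H]2[C@@H](C=O)[C@@H](O[Si](C(C)C)(C(C)C)C(C)C)C([C@@H](C)CO[Si](C)(C)C(C)(C)C)=C[C@]2(C)[C@H]1C
F10 | step 9 | (11R)-3β-angeloyloxy-12-(tert-butyldimethylsilyloxy)-8β-(triisopropylsilyloxy)-10βH-eremophil-6-ene-9β-carboxylic acid | C/C=C(/C)C(=O)O[C@H]1CC[C@@H]2[C@@H](C(=O)O)[C@@H](O[Si](C(C)C)(C(C)C)C(C)C)C([C@@H](C)CO[Si](C)(C)C(C)(C)C)=C[C@]2(C)[C@H]1C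
F11 | step 11 | tert-butyl (11R)-3β-angeloyloxy-12-hydroxy-8-oxo-10βH-eremophil-6-ene-9-carboxylate | C/C=C(/C)C(=O)O[C@H]1CC[C@@H]2C(C(=O)OC(C)(C)C)C(=O)C([C@@H](C)CO)=C[C@]2(C)[C@H]1C
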